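**Retrosynthetic overview**
1. Target 14 comes from flavan-4-ol 12 by oxidation of the C4 carbinol and removal of three methoxymethyl (MOM) groups; C4 is held one oxidation level low so that the strongly basic ring closure meets no enolisable carbonyl.
2. Key disconnection O1–C8a: ring C is closed last, from the acyclic (S)-1,3-diol 10, by base-induced loss of HBr to the C8≡C8a aryne of ring A and capture of C8a by the C2 alkoxide (cine substitution: bromide leaves C8, O1 enters at C8a).
3. Enabling feature: in ring A, C8 is the only unsubstituted CH and sits between C8a and the C7 oxygen. A bromine on C8 makes the neighbouring C8a–H removable, the C7 oxygen polarises the aryne towards attack at C8a, and the side chain on C4a lets O1 reach only C8a (six-membered ring).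
4. Diol 10 comes from Noyori–Ikariya transfer hydrogenation (sets C2 as S) of aldol 9, itself from the lithium enolate of ring B ketone 7 and ring A aldehyde 5.
5. Aldehyde 5 comes from 5-bromo-2,4-dihydroxybenzaldehyde 1: the same bromine blocks C5, so the Claisen rearrangement of the 4-O-prenyl ether can place the 1,1-dimethylallyl group only on C3 (future C6). Rings A and B are aromatic throughout.

Key step: step 7

Remark: locants C2–C8a are those of the chromanone; the carbinol carbon that becomes C4 is carried as a mixture (racemic in 9, both epimers in 10 and 12), because step 8 removes this centre.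

**Step 1**
Reactants: 1 5-bromo-2,4-dihydroxybenzaldehyde
Product: 2 5-bromo-2-hydroxy-4-[(3-methylbut-2-en-1-yl)oxy]benzaldehyde
Conditions: prenyl bromide (1.05 equiv), K2CO3 (1.1 equiv), acetone, rt
Reagents that add atoms: prenyl bromide (1-bromo-3-methylbut-2-ene), CC(C)=CCBr
Why: Williamson etherification; the 4-hydroxyl (para to the formyl group, not hydrogen-bonded) is the more acidic and more nucleophilic phenol, while the 2-hydroxyl is held in the hydrogen bond to the aldehyde, so mono-O-alkylation at O4 is expected.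

**Step 2**
Reactants: 2 5-bromo-2-hydroxy-4-[(3-methylbut-2-en-1-yl)oxy]benzaldehyde
Product: 4 5-bromo-2,4-dihydroxy-3-(2-methylbut-3-en-2-yl)benzaldehyde, via ortho-dienone 3 (not isolated)
Conditions: PhNEt2, 185 °C, sealed tube, argon
Reagents that add atoms: none
Why: Aromatic Claisen rearrangement; the [3,3] shift can deliver the allyl terminus only to C3 because the other ortho carbon (C5) carries bromine, and enolisation of dienone 3, fast in the amine solvent (which also suppresses acid-catalysed cyclisation onto the new alkene), should give the 1,1-dimethylallyl phenol.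

**Step 3**
Reactants: 4 5-bromo-2,4-dihydroxy-3-(2-methylbut-3-en-2-yl)benzaldehyde
Product: 5 5-bromo-2,4-bis(methoxymethoxy)-3-(2-methylbut-3-en-2-yl)benzaldehyde
Conditions: NaH (2.5 equiv), MOMCl (2.5 equiv), DMF, 0 °C → rt
Reagents that add atoms: chloromethyl methyl ether (MOMCl), COCCl
Why: Twofold Williamson-type O-alkylation of the phenoxides; sodium hydride is used because the 2-hydroxyl is hydrogen-bonded and flanked by the tertiary alkyl group, and the small, reactive MOMCl should still reach it.

**Step 4**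
Reactants: 6 1-(4-hydroxy-3-methoxyphenyl)ethanone (acetovanillone)
Product: 7 1-[3-methoxy-4-(methoxymethoxy)phenyl]ethanone
Conditions: NaH (1.05 equiv), MOMCl (1.1 equiv), THF/DMF, 0 °C → rt
Reagents that add atoms: chloromethyl methyl ether (MOMCl), COCCl
Why: Williamson-type O-alkylation; one equivalent of base removes only the phenolic proton, so the methyl ketone is not enolised.

**Step 5**
Reactants: 7 1-[3-methoxy-4-(methoxymethoxy)phenyl]ethanone; 5 5-bromo-2,4-bis(methoxymethoxy)-3-(2-methylbut-3-en-2-yl)benzaldehyde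
Product: 9 rac-3-[5-bromo-2,4-bis(methoxymethoxy)-3-(2-methylbut-3-en-2-yl)phenyl]-3-hydroxy-1-[3-methoxy-4-(methoxymethoxy)phenyl]propan-1-one, via lithium enolate 8 (not isolated)
Conditions: LiN(i-Pr)2 (LDA, 1.05 equiv), THF, −78 °C; then 5, −78 °C; AcOH (1.1 equiv), −78 °C
Reagents that add atoms: none
Why: Directed aldol addition of a kinetically formed lithium enolate of an aryl methyl ketone to an aromatic aldehyde; the new carbinol centre is formed without control, which is harmless because it becomes the C4 carbonyl in step 8, and the cold acidic quench should prevent retro-aldol cleavage and dehydration.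

**Step 6**
Reactants: 9 rac-3-[5-bromo-2,4-bis(methoxymethoxy)-3-(2-methylbut-3-en-2-yl)phenyl]-3-hydroxy-1-[3-methoxy-4-(methoxymethoxy)phenyl]propan-1-one
Product: 10 (1RS,3S)-1-[5-bromo-2,4-bis(methoxymethoxy)-3-(2-methylbut-3-en-2-yl)phenyl]-3-[3-methoxy-4-(methoxymethoxy)phenyl]propane-1,3-diol
Conditions: RuCl[(S,S)-TsDPEN](p-cymene) (2 mol%), HCO2Na (5 equiv), MeOH/H2O, 40 °C
Reagents that add atoms: none
Why: Noyori–Ikariya asymmetric transfer hydrogenation of an aryl alkyl ketone; outer-sphere hydride transfer from the (S,S)-TsDPEN ruthenium hydride, with the aryl group held against the η6-arene, should give the (S)-carbinol (the sense in which acetophenone gives (S)-1-phenylethanol) independently of the remote carbinol, and the near-neutral formate medium spares the acid-labile benzylic alcohol, the acetals, the aryl bromide and the alkene.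

**Step 7**
Reactants: 10 (1RS,3S)-1-[5-bromo-2,4-bis(methoxymethoxy)-3-(2-methylbut-3-en-2-yl)phenyl]-3-[3-methoxy-4-(methoxymethoxy)phenyl]propane-1,3-diol
Product: 12 (2S,4RS)-5,7-bis(methoxymethoxy)-2-[3-methoxy-4-(methoxymethoxy)phenyl]-6-(2-methylbut-3-en-2-yl)-3,4-dihydro-2H-chromen-4-ol, via aryne dialkoxide 11 (not isolated)
Conditions: lithium 2,2,6,6-tetramethylpiperidide (LiTMP, 4 equiv), THF, −78 °C → 0 °C; then H2O
Reagents that add atoms: none
Why: LiTMP converts 10 into its dilithium dialkoxide and then removes C8a–H, the only hydrogen on ring A and the one acidified by the ortho bromine; loss of LiBr gives the C8≡C8a aryne 11, the C2 alkoxide adds in the ring plane to C8a, and the C8 aryllithium so formed (held by the neighbouring OCH2OMe oxygen) is protonated on quench, so that O1 enters where hydrogen stood and C8 returns to CH (cine substitution). The closest known reaction type is the amide-base benzyne cyclisation of ω-(halophenyl)alkanols and ω-(halophenyl)alkylamines to chromans and tetrahydroquinolines. Ring C closes in a 6-exo-dig sense at the aryne carbon ortho to the side chain; O1 cannot reach C8 (that would need a meta-bridged seven-membered ring) and the C4 alkoxide could only close a four-membered ring. No stereocentre is formed: the C2–O bond is not touched, so the (S) centre from step 6 is carried through unchanged, and the C4 carbinol stays a mixture that step 8 erases. The step needs regioselectivity (O1 to C8a, not C8) and preference for intramolecular capture; the tether and the C7 alkoxy group, which directs nucleophiles to the distal carbon of 3-alkoxyarynes, both point to C8a, and LiTMP has no β-hydrogen to reduce the aryne and is too hindered to add to it. Because C4 is a carbinol and not a ketone, the basic medium finds no enolisable carbonyl, so retro-aldol cleavage and β-elimination, which would destroy the C2 centre, cannot occur.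

**Step 8**
Reactants: 12 (2S,4RS)-5,7-bis(methoxymethoxy)-2-[3-methoxy-4-(methoxymethoxy)phenyl]-6-(2-methylbut-3-en-2-yl)-3,4-dihydro-2H-chromen-4-ol (used crude)
Product: 13 (2S)-5,7-bis(methoxymethoxy)-2-[3-methoxy-4-(methoxymethoxy)phenyl]-6-(2-methylbut-3-en-2-yl)-2,3-dihydro-4H-chromen-4-one
Conditions: MnO2 (activated, excess), CH2Cl2, rt
Reagents that add atoms: none
Why: Oxidation of an electron-rich benzylic alcohol with MnO2 under neutral conditions; both C4 epimers should converge on one ketone, the acid-labile 4-ol is never exposed to acid, and the absence of base excludes ring opening (retro-oxa-Michael) and loss of configuration at C2.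

**Step 9**
Reactants: 13 (2S)-5,7-bis(methoxymethoxy)-2-[3-methoxy-4-(methoxymethoxy)phenyl]-6-(2-methylbut-3-en-2-yl)-2,3-dihydro-4H-chromen-4-one
Product: 14 (2S)-5,7-dihydroxy-2-(4-hydroxy-3-methoxyphenyl)-6-(2-methylbut-3-en-2-yl)-2,3-dihydro-4H-chromen-4-one
Conditions: HCl (1.25 M in MeOH), 0 °C → rt
Reagents that add atoms: none
Why: Acid-catalysed transacetalisation of the three aryl MOM ethers to methanol; dilute anhydrous acid at or below room temperature is chosen so that the monosubstituted alkene flanked by two phenols is not protonated, and the flavanone, which loses its configuration only under base, should keep C2.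

**Compound list**
1 | 5-bromo-2,4-dihydroxybenzaldehyde | O=Cc1cc(Br)c(O)cc1O | starting material
2 | 5-bromo-2-hydroxy-4-[(3-methylbut-2-en-1-yl)oxy]benzaldehyde | O=Cc1cc(Br)c(OCC=C(C)C)cc1O | intermediate
3 | 5-bromo-2-hydroxy-3-(2-methylbut-3-en-2-yl)-4-oxocyclohexa-1,5-diene-1-carbaldehyde (ortho-dienone, racemic) | O=CC1=C(O)C(C(C)(C)C=C)C(=O)C(Br)=C1 | intermediate
4 | 5-bromo-2,4-dihydroxy-3-(2-methylbut-3-en-2-yl)benzaldehyde | O=Cc1cc(Br)c(O)c(C(C)(C)C=C)c1O | intermediate
5 | 5-bromo-2,4-bis(methoxymethoxy)-3-(2-methylbut-3-en-2-yl)benzaldehyde | O=Cc1cc(Br)c(OCOC)c(C(C)(C)C=C)c1OCOC | intermediate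
6 | 1-(4-hydroxy-3-methoxyphenyl)ethanone (acetovanillone) | CC(=O)c1ccc(O)c(OC)c1 | starting material
7 | 1-[3-methoxy-4-(methoxymethoxy)phenyl]ethanone | CC(=O)c1ccc(OCOC)c(OC)c1 | intermediate
8 | lithium 1-[3-methoxy-4-(methoxymethoxy)phenyl]ethenolate | [Li+].[O-]C(=C)c1ccc(OCOC)c(OC)c1 | intermediate
9 | rac-3-[5-bromo-2,4-bis(methoxymethoxy)-3-(2-methylbut-3-en-2-yl)phenyl]-3-hydroxy-1-[3-methoxy-4-(methoxymethoxy)phenyl]propan-1-one | O=C(CC(O)c1cc(Br)c(OCOC)c(C(C)(C)C=C)c1OCOC)c1ccc(OCOC)c(OC)c1 | intermediate
10 | (1RS,3S)-1-[5-bromo-2,4-bis(methoxymethoxy)-3-(2-methylbut-3-en-2-yl)phenyl]-3-[3-methoxy-4-(methoxymethoxy)phenyl]propane-1,3-diol | OC(C[C@H](O)c1ccc(OCOC)c(OC)c1)c1cc(Br)c(OCOC)c(C(C)(C)C=C)c1OCOC | intermediate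
11 | dilithium (1RS,3S)-1-[5,6-didehydro-2,4-bis(methoxymethoxy)-3-(2-methylbut-3-en-2-yl)phenyl]-3-[3-methoxy-4-(methoxymethoxy)phenyl]propane-1,3-diolate (aryne) | [Li+].[Li+].[O-]C(C[C@H]([O-])c1ccc(OCOC)c(OC)c1)C1=C(OCOC)C(C(C)(C)C=C)=C(OCOC)C#C1 | intermediate
12 | (2S,4RS)-5,7-bis(methoxymethoxy)-2-[3-methoxy-4-(methoxymethoxy)phenyl]-6-(2-methylbut-3-en-2-yl)-3,4-dihydro-2H-chromen-4-ol | C=CC(C)(C)c1c(OCOC)cc2c(c1OCOC)C(O)C[C@@H](c1ccc(OCOC)c(OC)c1)O2 | intermediate
13 | (2S)-5,7-bis(methoxymethoxy)-2-[3-methoxy-4-(methoxymethoxy)phenyl]-6-(2-methylbut-3-en-2-yl)-2,3-dihydro-4H-chromen-4-one | C=CC(C)(C)c1c(OCOC)cc2c(c1OCOC)C(=O)C[C@@H](c1ccc(OCOC)c(OC)c1)O2 | intermediate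
14 | (2S)-5,7-dihydroxy-2-(4-hydroxy-3-methoxyphenyl)-6-(2-methylbut-3-en-2-yl)-2,3-dihydro-4H-chromen-4-one | C=CC(C)(C)c1c(O)cc2c(c1O)C(=O)C[C@@H](c1ccc(O)c(OC)c1)O2 | target

**Step count**
Total: 9 steps. Longest linear sequence: 8 steps (1 → 2 → 4 → 5 → 9 → 10 → 12 → 13 → 14).

**Steps most likely to fail**

Step 7 (key step). The twofold lithium alkoxide may slow or prevent removal of C8a–H, or the aryne may be consumed by intermolecular addition or by hydride transfer from the C2 carbinol C–H before O1 closes the ring. The fallback replaces cine substitution by ipso substitution, with the leaving group already on C8a. It sets out from 7 (used as enolate 8, as in step 5) together with commercial 2,4,6-trihydroxybenzaldehyde F1, and rejoins the route at 12. F1 is prenylated at its free para hydroxyl (prenyl bromide, K2CO3) to give 2,6-dihydroxy-4-[(3-methylbut-2-en-1-yl)oxy]benzaldehyde F2. Claisen rearrangement to either of its two equivalent ortho carbons (PhNEt2, 185 °C) should give 2,4,6-trihydroxy-3-(2-methylbut-3-en-2-yl)benzaldehyde F3. MOM protection of the non-chelated 4-hydroxyl gives F4, 2,6-dihydroxy-4-(methoxymethoxy)-3-(2-methylbut-3-en-2-yl)benzaldehyde F4. Triflation (PhNTf2, 1 equiv, K2CO3) of the less hindered chelated hydroxyl, the one remote from the tertiary alkyl group, gives the aryl triflate F5, and MOM protection of the last hydroxyl (NaH, MOMCl) gives the bis-MOM aryl triflate F6. Aldol addition of 8 to F6 gives the racemic triflate aldol F7, and the transfer hydrogenation of step 6 gives the (3S)-diol triflate F8. Intramolecular Pd-catalysed etherification of the aryl triflate by the (S)-carbinol (Pd(OAc)2, 2-(di-tert-butylphosphino)-1,1'-binaphthyl, K3PO4, toluene, 80 °C) should then close O1–C8a with retention at C2 and give 12.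

Step 2. At 185 °C the prenyl ether may fragment to phenol 1 and isoprene, or the product may cyclise thermally onto its own alkene to a dihydrobenzofuran. The fallback builds the aryl–C(quaternary) bond by cross-coupling instead of a sigmatropic shift; it sets out from 1 and rejoins at 5. Iodination of 1 at C3, the only activated free position (N-iodosuccinimide, MeCN), gives 5-bromo-2,4-dihydroxy-3-iodobenzaldehyde F9. Twofold MOM protection (NaH, MOMCl) gives 5-bromo-3-iodo-2,4-bis(methoxymethoxy)benzaldehyde F10. A ligand-controlled, γ-selective Suzuki–Miyaura coupling of the C–I bond with 3-methylbut-2-enylboronic acid pinacol ester (Pd(OAc)2, bulky dialkylbiarylphosphine, K3PO4, THF/H2O) should give the branched 1,1-dimethylallyl arene 5, with the C–Br bond left for step 7.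

Step 6. Facial selectivity or turnover may be poor with this electron-rich β-hydroxy ketone, and the doubly activated benzylic carbinol may ionise and eliminate during a long reaction. The fallback protects that carbinol and uses a stoichiometric borane reduction steered by a chiral oxazaborolidine; it sets out from 9 and rejoins at 10. Silylation (TBSOTf, 2,6-lutidine, CH2Cl2, −78 °C) gives the silyl ether of 9, F11. Corey–Bakshi–Shibata reduction ((R)-Me-CBS oxazaborolidine, BH3·SMe2, THF, −20 °C) should give the (1S)-alcohol F12; the silyl ether prevents substrate-directed hydride delivery from a boron alkoxide at the racemic centre. Tetrabutylammonium fluoride (THF, 0 °C) then gives 10.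

**Further compounds**
F1 | step 7 | 2,4,6-trihydroxybenzaldehyde | O=Cc1c(O)cc(O)cc1O
F2 | step 7 | 2,6-dihydroxy-4-[(3-methylbut-2-en-1-yl)oxy]benzaldehyde | O=Cc1c(O)cc(OCC=C(C)C)cc1O
F3 | step 7 | 2,4,6-trihydroxy-3-(2-methylbut-3-en-2-yl)benzaldehyde | O=Cc1c(O)cc(O)c(C(C)(C)C=C)c1O
F4 | step 7 | 2,6-dihydroxy-4-(methoxymethoxy)-3-(2-methylbut-3-en-2-yl)benzaldehyde | O=Cc1c(O)cc(OCOC)c(C(C)(C)C=C)c1O
F5 | step 7 | 2-formyl-3-hydroxy-5-(methoxymethoxy)-4-(2-methylbut-3-en-2-yl)phenyl trifluoromethanesulfonate | O=Cc1c(OS(=O)(=O)C(F)(F)F)cc(OCOC)c(C(C)(C)C=C)c1O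
F6 | step 7 | 2-formyl-3,5-bis(methoxymethoxy)-4-(2-methylbut-3-en-2-yl)phenyl trifluoromethanesulfonate | O=Cc1c(OS(=O)(=O)C(F)(F)F)cc(OCOC)c(C(C)(C)C=C)c1OCOC
F7 | step 7 | rac-2-{1-hydroxy-3-[3-methoxy-4-(methoxymethoxy)phenyl]-3-oxopropyl}-3,5-bis(methoxymethoxy)-4-(2-methylbut-3-en-2-yl)phenyl trifluoromethanesulfonate | O=C(CC(O)c1c(OS(=O)(=O)C(F)(F)F)cc(OCOC)c(C(C)(C)C=C)c1OCOC)c1ccc(OCOC)c(OC)c1
F8 | step 7 | 2-{(1RS,3S)-1,3-dihydroxy-3-[3-methoxy-4-(methoxymethoxy)phenyl]propyl}-3,5-bis(methoxymethoxy)-4-(2-methylbut-3-en-2-yl)phenyl trifluoromethanesulfonate | OC(C[C@H](O)c1ccc(OCOC)c(OC)c1)c1c(OS(=O)(=O)C(F)(F)F)cc(OCOC)c(C(C)(C)C=C)c1OCOC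
F9 | step 2 | 5-bromo-2,4-dihydroxy-3-iodobenzaldehyde | O=Cc1cc(Br)c(O)c(I)c1O
F10 | step 2 | 5-bromo-3-iodo-2,4-bis(methoxymethoxy)benzaldehyde | O=Cc1cc(Br)c(OCOC)c(I)c1OCOC
F11 | step 6 | rac-3-[5-bromo-2,4-bis(methoxymethoxy)-3-(2-methylbut-3-en-2-yl)phenyl]-3-[(tert-butyldimethylsilyl)oxy]-1-[3-methoxy-4-(methoxymethoxy)phenyl]propan-1-one | CC(C)(C)[Si](C)(C)OC(CC(=O)c1ccc(OCOC)c(OC)c1)c1cc(Br)c(OCOC)c(C(C)(C)C=C)c1OCOC
F12 | step 6 | (1S,3RS)-3-[5-bromo-2,4-bis(methoxymethoxy)-3-(2-methylbut-3-en-2-yl)phenyl]-3-[(tert-butyldimethylsilyl)oxy]-1-[3-methoxy-4-(methoxymethoxy)phenyl]propan-1-ol | CC(C)(C)[Si](C)(C)OC(C[C@H](O)c1ccc(OCOC)c(OC)c1)c1cc(Br)c(OCOC)c(C(C)(C)C=C)c1OCOC
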